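## Structural features

The target consists of two flavan units. The upper unit is a 3-deoxyflavan (benzo ring A, 4-hydroxyphenyl ring B, pyran ring C). The lower unit is a flavan-3,4-diol (benzo ring D, 4-hydroxyphenyl ring E, pyran ring F). The only bond between the halves joins upper C4, a diarylmethine carbon, to C6 of ring D, which is para to the ring-F oxygen O1 and ortho to the 7-hydroxyl. Ring F carries three contiguous stereocentres, C2 (aryl), C3 (OH) and C4 (OH), all on one face (2R,3R,4R). Ring C carries two 1,3-related centres, C2 (aryl) and C4 (ring D), trans to each other (2S,4S). The fragile groups are the two 7,8-dihydroxylated benzo rings and two further phenols (oxidation once free, worst under base), the lower C4–OH (benzylic and para to O7, so prone to ionisation and hydrogenolysis), and both O1–C2 bonds (benzylic ethers of oxygenated aryl groups, which acid can open with loss of C2 configuration). The main difficulty is the all-cis triad of ring F, where the diol sits on the face of the C2 aryl group, the face that a reagent approaching a flav-3-ene avoids. The second difficulty is the trans 2,4 relation in ring C, which is not the thermodynamically preferred one. The key step uses the C3=C4 double bond of a ring-F flav-3-ene: the C2 aryl sends the first electrophile to the far face, O7 (para to C4a) places the positive charge at C4, and a neighbouring acetate then returns both oxygens to the aryl face.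

## Logic of the disconnections

**27 to 26.** The six phenolic O–CH2Ph bonds are cut last. The free hexaphenol is sensitive to air and base, so it should appear only in a neutral final step. The forward hydrogenolysis must spare the benzylic lower C4–OH and both O1–C2 bonds.

**26 to 25.** The lower 3,4-diol is traced back to its cis-fused cyclic carbonate. This electron-poor mask makes the benzylic C4–O bond a poor leaving group under Lewis acid and needs only mild base for removal, so no acid touches the diol at either end. The forward methanolysis is run while all phenols are still benzylated.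

**25 to 23 and 24.** The upper C2–aryl bond (ring C to ring B) is cut. C2 becomes the carbon of a cyclic oxocarbenium ion and ring B an aryl nucleophile. This removes ring B and one stereocentre. The forward step must deliver the aryl group anti to the C4 substituent and must ionise the anomeric acetate without ionising lower C4–O.

**23 to 17 and 21 (through 22).** The upper C4–C4a bond and the O1–C2 bond of ring C are cut. Upper C4 is the β-carbon of an enal on ring D, and ring A is a phenol that supplies both the carbon nucleophile and the ring oxygen. This divides the molecule into the lower unit with a three-carbon chain and a simple phenol. The forward step needs catalyst control of the β-face (upper C4) and attack ortho to the phenolic OH.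

**17 to 16 to 13 and 14.** The carbonate is traced back to the diol and the C6–Cα bond on ring D is cut. Ring D is an aryl bromide and the three-carbon chain an alkenyl boronate with a masked aldehyde. The forward coupling must work on an electron-rich, ortho-substituted bromide beside a free diol, and the acetal must hydrolyse under acid too mild to ionise C4–OH.

**13 to 10.** The C3–O and C4–O bonds of ring F are cut, leaving the C3=C4 alkene. One existing stereocentre (C2) must control two new ones. The forward step must place both oxygens cis to the C2 aryl, against the steric bias. The bromine at C6 is kept as a spectator: it blocks the most nucleophilic arene position against electrophilic iodine and is the later coupling handle.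

**10 to 9 to 8.** The alkene is traced to the C4 alcohol and then the C4 ketone. The forward dehydration must avoid protic acid, because O1–C2 in 10 is both allylic and benzylic.

**8 to 6 and 7.** The C2–aryl bond (ring F to ring E) is cut. Ring E adds as an arylboronic acid to the β-carbon of a chromone, which sets the only stereocentre that is not relayed from another. The forward step needs high enantioselectivity and tolerance of the aryl bromide.

**6 to 3 and 4; 3 to 2 to 1.** O1–C2 and C2–C3 of ring F are cut, so C2 comes from a one-carbon amide acetal and the rest from an o-hydroxyacetophenone. The bromine and the two benzyl groups are removed in turn. Bromination must go para to the free phenol, and benzylation must leave the hydrogen-bonded 2-OH free.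

**21 to 19 to 18.** The phenolic C–O bond is traced to a formyl group (aryl migration to oxygen) and the benzyl ethers to a catechol aldehyde. The forward oxidation needs aryl, not hydride, migration.

## Other disconnections considered

**Alternative 1:** This cuts C3–C4 and O1–C2 of ring C. A chiral phosphoric acid would dehydrate the diaryl carbinol A2 to the E ortho-quinone methide of ring A, which adds an alkyl vinyl ether endo to give the 2,4-cis acetal A1.
- **In favour:** The quinone methide is a stronger electrophile than the donor-substituted iminium ion of step 12, and A1 has the oxidation level of 23, so the C2 arylation of step 13 would follow unchanged.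
- **Against:** A2 needs an aryl-metal addition to an aldehyde. That excludes the carbonate and forces an acetonide, whose benzylic C4–O bond must then face a Brønsted acid, a Lewis acid and finally acidic removal.
- **Comparison:** On mechanism this alternative is the better way to make the upper C4–C4a bond. On structure it is equal, since both plans rely on catalyst control remote from the lower stereocentres. On step economy it is equal or one step longer. It leaves the all-cis diol problem untouched.

**Alternative 2:** This cuts C3–C4 and O1–C2 of ring F. A chiral phosphoric acid would ionise the acetal A4 to a benzyloxy ortho-quinone methide, which adds the Z enol pivalate A5 to give the all-cis chroman A3.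
- **In favour:** Ring F and all three stereocentres arise in one convergent step from two achiral pieces. That is clearly better in step economy than the seven steps to 13.
- **Against:** Enantiocontrol for an alkoxy quinone methide with hydrogen on the methide carbon is less secure. The E/Z geometry of that methide decides C4. An enol ester is a weak 2π partner. The final hydrogenolysis would have to cut O–CH2Ph and not C4–O at a benzylic benzyl ether.
- **Comparison:** On structure the products are equivalent. On mechanism the chosen plan is more predictable, because it sets one centre by catalysis and relays it stepwise. On step economy alternative 2 is better.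

**Alternative 3:** This cuts O1–C2 of ring F. The phenol ketone A7 would close to its hemiketal, and a silane with a silyl triflate would reduce the derived C2 oxocarbenium ion to the protected flavan A6.
- **In favour:** Hydride should attack the convex face of the cis-fused acetonide, so the 2,3-cis relation follows the steric bias instead of opposing it. On the reliability of the triad this alternative is the better one. C3 and C4 could come from a reagent-controlled cis-dihydroxylation of a 7,8-dioxygenated coumarin alkene.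
- **Against:** The sequence is longer (dihydroxylation, protection, aryl addition to the lactone, then cyclisation). The α-oxygenated aryl ketone A7 can epimerise at C3. The silyl triflate meets a benzylic acetal C4–O bond para to O7.
- **Comparison:** The chosen plan is shorter, takes C2 from a catalytic C–C bond formation, and keeps strong acid away from the diol. Alternative 3 is mechanistically simpler at the step that sets the stereochemistry.

Key step: step 7

**Remarks on the chemistry**

- Ring letters: A/B/C for the upper unit, D/E/F for the lower unit; Bn = benzyl.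
- Assumption: the Pd/pyridine-oxazoline addition follows the facial sense known for 3-substituted cyclohexenones, so the (R)-tert-butyl ligand should give the (2S)-chromanone. If the sense were opposite, the antipodal ligand would be used.
- Assumption: 14, 24 and (R)-t-BuPyOx are catalogue compounds.
- CIP note: no centre is inverted after it is set, but some descriptors change with the substituents. Lower C2 is S in 8–10 and R from 11 on. Lower C3 is S in the carbonates and R in the diols. Upper C4 is R in the benzylated dimers and S in 27.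

## Route

**Step 1**
Reactants: 1 2,3,4-trihydroxyacetophenone
Product: 2 1-[3,4-bis(benzyloxy)-2-hydroxyphenyl]ethan-1-one
Conditions: BnBr (2.1 equiv), K2CO3, DMF, rt
Reagents that add atoms: benzyl bromide, BrCc1ccccc1
Why: Williamson ether synthesis; the 2-OH is hydrogen-bonded to the acetyl carbonyl and is the least nucleophilic, so two equivalents of halide should alkylate only O3 and O4.

**Step 2**
Reactants: 2 1-[3,4-bis(benzyloxy)-2-hydroxyphenyl]ethan-1-one
Product: 3 1-[3,4-bis(benzyloxy)-5-bromo-2-hydroxyphenyl]ethan-1-one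
Conditions: NBS (1.02 equiv), MeCN, 0 °C to rt
Reagents that add atoms: N-bromosuccinimide, O=C1CCC(=O)N1Br
Why: Electrophilic aromatic bromination; C5 is para to the free phenol and ortho to the 4-benzyloxy group and is the only strongly activated open position, and it becomes C6 of ring D.

**Step 3**
Reactants: 3 1-[3,4-bis(benzyloxy)-5-bromo-2-hydroxyphenyl]ethan-1-one; 4 N,N-dimethylformamide dimethyl acetal
Product: 6 7,8-bis(benzyloxy)-6-bromo-4H-chromen-4-one, via enaminone 5 (not isolated)
Conditions: 4 (2 equiv), toluene, 100 °C; then conc. HCl, CH2Cl2, 40 °C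
Reagents that add atoms: none
Why: Enaminone route to chromones; the methyl ketone condenses with the amide acetal, then acid promotes conjugate addition of the phenol and loss of dimethylamine, the acetal carbon becoming C2.

**Step 4**
Reactants: 6 7,8-bis(benzyloxy)-6-bromo-4H-chromen-4-one; 7 4-(benzyloxy)phenylboronic acid
Product: 8 (2S)-7,8-bis(benzyloxy)-2-[4-(benzyloxy)phenyl]-6-bromochroman-4-one
Conditions: Pd(OCOCF3)2 (5 mol%), (R)-t-BuPyOx (6 mol%), NH4PF6 (30 mol%), H2O (5 equiv), ClCH2CH2Cl, 60 °C
Reagents that add atoms: none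
Why: Enantioselective Pd-catalysed conjugate addition of an arylboronic acid to a chromone (transmetalation, face-selective carbopalladation, protonolysis); the tert-butyl group of the ligand should select the face that gives 2S, and the cycle stays at divalent palladium, so the aryl bromide should survive.

**Step 5**
Reactants: 8 (2S)-7,8-bis(benzyloxy)-2-[4-(benzyloxy)phenyl]-6-bromochroman-4-one
Product: 9 (2S,4S)-7,8-bis(benzyloxy)-2-[4-(benzyloxy)phenyl]-6-bromochroman-4-ol
Conditions: NaBH4, MeOH/THF, 0 °C
Reagents that add atoms: none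
Why: Borohydride reduction of the aryl ketone; axial hydride delivery should give the equatorial alcohol cis to the C2 aryl, and the medium is too weakly basic to open ring F by retro-oxa-Michael reaction, so C2 is kept (the C4 centre is removed in step 6).

**Step 6**
Reactants: 9 (2S,4S)-7,8-bis(benzyloxy)-2-[4-(benzyloxy)phenyl]-6-bromochroman-4-ol
Product: 10 (2S)-7,8-bis(benzyloxy)-2-[4-(benzyloxy)phenyl]-6-bromo-2H-chromene
Conditions: Ph2S[OC(CF3)2Ph]2 (1.3 equiv), CH2Cl2, 0 °C to rt
Reagents that add atoms: none
Why: Martin sulfurane dehydration of a secondary benzylic alcohol; the alkoxysulfonium intermediate eliminates toward C3 to the conjugated alkene, and the absence of protic acid protects the allylic, benzylic O1–C2 bond and so the C2 configuration.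

**Step 7**
Reactants: 10 (2S)-7,8-bis(benzyloxy)-2-[4-(benzyloxy)phenyl]-6-bromo-2H-chromene
Product: 13 (2R,3R,4R)-7,8-bis(benzyloxy)-2-[4-(benzyloxy)phenyl]-6-bromochroman-3,4-diol, via iodo acetate 11 (not isolated), via hydroxy acetate 12 (not isolated)
Conditions: I2 (1.05 equiv), AgOAc (2.3 equiv), AcOH, rt, dark; then H2O (1.5 equiv) in AcOH, 60–90 °C; filter; K2CO3, MeOH, rt
Reagents that add atoms: silver acetate, CC(=O)[O-].[Ag+] (one acetate supplies both new oxygen atoms); water, O (its oxygen ends only in the acetyl group of 12)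
Why: Woodward cis-hydroxylation (the wet variant of the Prévost reaction), here on a cyclic styrene-type alkene. Electrophilic iodine from I2/AgOAc should add to C3=C4 on the face away from the C2 aryl, with positive charge developing at C4, where O7 (para to C4a) and O1 stabilise it. Acetate then enters at C4 anti to iodine, on the aryl face, to give 11. On warming with AgOAc the acetate carbonyl oxygen displaces iodide at C3 with inversion, forming a transient cis-fused 2-methyl-1,3-dioxolan-2-ylium ion on the aryl face (5-exo attack; no ring of the product is closed). Water opens this ion at its acetal carbon to 12, and methanolysis gives 13. C4 is controlled by the anti opening, which the C3 iodine dictates and the C2 aryl ultimately sets; C3 is controlled by the inversion in the neighbouring-group displacement, so both oxygens end cis to the aryl. The step needs face selectivity relative to C2, secured by the aryl group next to C3, and alkene-over-arene selectivity, secured by the C6 bromine and by one equivalent of iodine. If the C4 acetate epimerises through the cation, only the trans iodo acetate can participate, so the sequence should still converge on the all-cis product.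

**Step 8**
Reactants: 13 (2R,3R,4R)-7,8-bis(benzyloxy)-2-[4-(benzyloxy)phenyl]-6-bromochroman-3,4-diol; 14 (E)-2-(3,3-diethoxyprop-1-en-1-yl)-4,4,5,5-tetramethyl-1,3,2-dioxaborolane
Product: 16 (E)-3-[(2R,3R,4R)-7,8-bis(benzyloxy)-2-[4-(benzyloxy)phenyl]-3,4-dihydroxychroman-6-yl]prop-2-enal, via diethyl acetal 15 (not isolated)
Conditions: Pd(OAc)2 (5 mol%), SPhos (10 mol%), K3PO4, 1,4-dioxane/H2O, 80 °C; then 1 M HCl, THF, 0 °C, brief
Reagents that add atoms: water, O
Why: Suzuki–Miyaura coupling of the aryl bromide with an alkenyl boronate, with retention of E geometry and tolerance of the free diol; the allylic diethyl acetal hydrolyses in cold dilute acid far faster than C4–OH can ionise.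

**Step 9**
Reactants: 16 (E)-3-[(2R,3R,4R)-7,8-bis(benzyloxy)-2-[4-(benzyloxy)phenyl]-3,4-dihydroxychroman-6-yl]prop-2-enal
Product: 17 (2R,3S,4R)-7,8-bis(benzyloxy)-2-[4-(benzyloxy)phenyl]-6-[(E)-3-oxoprop-1-en-1-yl]chroman-3,4-diyl carbonate
Conditions: CDI (1.5 equiv), DMAP (cat.), CH2Cl2, rt
Reagents that add atoms: 1,1'-carbonyldiimidazole, O=C(n1ccnc1)n1ccnc1
Why: Cyclic carbonate formation from a cis-1,2-diol without acid or chloride; the carbonate should keep the benzylic C4–O bond from ionising under the Lewis acid of step 13 and later comes off with mild base.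

**Step 10**
Reactants: 18 2,3-dihydroxybenzaldehyde
Product: 19 2,3-bis(benzyloxy)benzaldehyde
Conditions: BnBr (2.3 equiv), K2CO3, DMF, 60 °C
Reagents that add atoms: benzyl bromide, BrCc1ccccc1
Why: Williamson ether synthesis on both phenols.

**Step 11**
Reactants: 19 2,3-bis(benzyloxy)benzaldehyde
Product: 21 2,3-bis(benzyloxy)phenol, via aryl formate 20 (not isolated)
Conditions: mCPBA, CH2Cl2, rt; then K2CO3, MeOH, rt
Reagents that add atoms: 3-chloroperbenzoic acid, OOC(=O)c1cccc(Cl)c1
Why: Baeyer–Villiger oxidation of an electron-rich benzaldehyde (Dakin-type); the alkoxy-substituted aryl group migrates in preference to hydride, and the formate is methanolysed in the same flask.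

**Step 12**
Reactants: 17 (2R,3S,4R)-7,8-bis(benzyloxy)-2-[4-(benzyloxy)phenyl]-6-[(E)-3-oxoprop-1-en-1-yl]chroman-3,4-diyl carbonate; 21 2,3-bis(benzyloxy)phenol
Product: 23 (2R,3S,4R)-6-[(4R)-2-acetoxy-7,8-bis(benzyloxy)chroman-4-yl]-7,8-bis(benzyloxy)-2-[4-(benzyloxy)phenyl]chroman-3,4-diyl carbonate (both anomers), via lactol 22 (not isolated)
Conditions: (S)-2-[diphenyl(trimethylsilyloxy)methyl]pyrrolidine (20 mol%), PhCO2H (20 mol%), 21 (1.5 equiv), toluene, 0 °C to rt; then Ac2O, pyridine, DMAP (cat.), 0 °C
Reagents that add atoms: acetic anhydride, CC(=O)OC(C)=O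
Why: Iminium-ion-catalysed Friedel–Crafts alkylation and hemiacetalisation of a phenol with an enal; the silyloxydiphenylmethyl group shields one face of the E iminium ion, so C6 of 21 (ortho to OH, para to the 3-benzyloxy group) should attack the β-carbon from the open face and set upper C4 as required, after which the phenol closes onto the aldehyde and the lactol is acetylated.

**Step 13**
Reactants: 23 (2R,3S,4R)-6-[(4R)-2-acetoxy-7,8-bis(benzyloxy)chroman-4-yl]-7,8-bis(benzyloxy)-2-[4-(benzyloxy)phenyl]chroman-3,4-diyl carbonate; 24 potassium [4-(benzyloxy)phenyl]trifluoroborate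
Product: 25 (2R,3S,4R)-7,8-bis(benzyloxy)-6-[(2S,4R)-7,8-bis(benzyloxy)-2-[4-(benzyloxy)phenyl]chroman-4-yl]-2-[4-(benzyloxy)phenyl]chroman-3,4-diyl carbonate
Conditions: 24 (2 equiv), BF3·OEt2 (3 equiv), CH2Cl2/MeCN, −78 to −40 °C
Reagents that add atoms: none
Why: Lewis acid-promoted substitution of an anomeric acetate by an aryltrifluoroborate through the cyclic oxocarbenium ion; the aryldifluoroborane formed in the flask transfers its aryl group through the ipso carbon, and attack anti to the C4 substituent (axial attack on the half-chair) should give the kinetic 2,4-trans product, while low temperature and the carbonate keep lower C4–O and the new O1–C2 bond from ionising.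

**Step 14**
Reactants: 25 (2R,3S,4R)-7,8-bis(benzyloxy)-6-[(2S,4R)-7,8-bis(benzyloxy)-2-[4-(benzyloxy)phenyl]chroman-4-yl]-2-[4-(benzyloxy)phenyl]chroman-3,4-diyl carbonate
Product: 26 (2R,3R,4R)-7,8-bis(benzyloxy)-6-[(2S,4R)-7,8-bis(benzyloxy)-2-[4-(benzyloxy)phenyl]chroman-4-yl]-2-[4-(benzyloxy)phenyl]chroman-3,4-diol
Conditions: K2CO3 (0.5 equiv), MeOH/THF, rt
Reagents that add atoms: none
Why: Base-catalysed methanolysis of the cyclic carbonate by acyl–oxygen cleavage, so C3 and C4 are untouched; all phenols are still benzylated, so no oxidation-prone phenoxide is present.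

**Step 15**
Reactants: 26 (2R,3R,4R)-7,8-bis(benzyloxy)-6-[(2S,4R)-7,8-bis(benzyloxy)-2-[4-(benzyloxy)phenyl]chroman-4-yl]-2-[4-(benzyloxy)phenyl]chroman-3,4-diol
Product: 27 (2R,3R,4R)-6-[(2S,4S)-7,8-dihydroxy-2-(4-hydroxyphenyl)chroman-4-yl]-2-(4-hydroxyphenyl)chroman-3,4,7,8-tetrol
Conditions: H2 (1 atm), Pd/C (10%), THF/MeOH, rt, stopped after six equivalents of H2
Reagents that add atoms: none
Why: Hydrogenolysis of six aryl benzyl ethers under neutral conditions; these should cleave much faster than the secondary benzylic C4–OH or the ring O1–C2 bonds, and the product needs only filtration under inert gas.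

## Compound list

1 | 2,3,4-trihydroxyacetophenone | CC(=O)c1ccc(O)c(O)c1O | starting material
2 | 1-[3,4-bis(benzyloxy)-2-hydroxyphenyl]ethan-1-one | CC(=O)c1ccc(OCc9ccccc9)c(OCc9ccccc9)c1O | intermediate
3 | 1-[3,4-bis(benzyloxy)-5-bromo-2-hydroxyphenyl]ethan-1-one | CC(=O)c1cc(Br)c(OCc9ccccc9)c(OCc9ccccc9)c1O | intermediate
4 | N,N-dimethylformamide dimethyl acetal | COC(OC)N(C)C | starting material
5 | (E)-1-[3,4-bis(benzyloxy)-5-bromo-2-hydroxyphenyl]-3-(dimethylamino)prop-2-en-1-one (not isolated) | CN(C)/C=C/C(=O)c1cc(Br)c(OCc9ccccc9)c(OCc9ccccc9)c1O | intermediate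
6 | 7,8-bis(benzyloxy)-6-bromo-4H-chromen-4-one | O=c1ccoc2c(OCc9ccccc9)c(OCc9ccccc9)c(Br)cc12 | intermediate
7 | 4-(benzyloxy)phenylboronic acid | OB(O)c1ccc(OCc9ccccc9)cc1 | starting material
8 | (2S)-7,8-bis(benzyloxy)-2-[4-(benzyloxy)phenyl]-6-bromochroman-4-one | Brc1cc2c(c(OCc9ccccc9)c1OCc9ccccc9)O[C@H](c3ccc(OCc9ccccc9)cc3)CC2=O | intermediate
9 | (2S,4S)-7,8-bis(benzyloxy)-2-[4-(benzyloxy)phenyl]-6-bromochroman-4-ol (2,4-cis) | Brc1cc2c(c(OCc9ccccc9)c1OCc9ccccc9)O[C@H](c3ccc(OCc9ccccc9)cc3)C[C@@H]2O | intermediate
10 | (2S)-7,8-bis(benzyloxy)-2-[4-(benzyloxy)phenyl]-6-bromo-2H-chromene | Brc1cc2c(c(OCc9ccccc9)c1OCc9ccccc9)O[C@H](c3ccc(OCc9ccccc9)cc3)C=C2 | intermediate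
11 | (2R,3R,4R)-7,8-bis(benzyloxy)-2-[4-(benzyloxy)phenyl]-6-bromo-3-iodochroman-4-yl acetate, iodine trans and acetate cis to the C2 aryl (not isolated) | Brc1cc2c(c(OCc9ccccc9)c1OCc9ccccc9)O[C@H](c3ccc(OCc9ccccc9)cc3)[C@@H](I)[C@@H]2OC(C)=O | intermediate
12 | (2R,3R,4R)-7,8-bis(benzyloxy)-2-[4-(benzyloxy)phenyl]-6-bromo-4-hydroxychroman-3-yl acetate, all-cis; drawn as the 3-acetate, the 4-acetate from acyl migration gives the same diol (not isolated) | Brc1cc2c(c(OCc9ccccc9)c1OCc9ccccc9)O[C@H](c3ccc(OCc9ccccc9)cc3)[C@H](OC(C)=O)[C@@H]2O | intermediate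
13 | (2R,3R,4R)-7,8-bis(benzyloxy)-2-[4-(benzyloxy)phenyl]-6-bromochroman-3,4-diol (all-cis) | Brc1cc2c(c(OCc9ccccc9)c1OCc9ccccc9)O[C@H](c3ccc(OCc9ccccc9)cc3)[C@H](O)[C@@H]2O | intermediate
14 | (E)-2-(3,3-diethoxyprop-1-en-1-yl)-4,4,5,5-tetramethyl-1,3,2-dioxaborolane | CCOC(OCC)/C=C/B1OC(C)(C)C(C)(C)O1 | starting material
15 | (2R,3R,4R)-7,8-bis(benzyloxy)-2-[4-(benzyloxy)phenyl]-6-[(E)-3,3-diethoxyprop-1-en-1-yl]chroman-3,4-diol (not isolated) | CCOC(OCC)/C=C/c1cc2c(c(OCc9ccccc9)c1OCc9ccccc9)O[C@H](c3ccc(OCc9ccccc9)cc3)[C@H](O)[C@@H]2O | intermediate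
16 | (E)-3-[(2R,3R,4R)-7,8-bis(benzyloxy)-2-[4-(benzyloxy)phenyl]-3,4-dihydroxychroman-6-yl]prop-2-enal | O=C/C=C/c1cc2c(c(OCc9ccccc9)c1OCc9ccccc9)O[C@H](c3ccc(OCc9ccccc9)cc3)[C@H](O)[C@@H]2O | intermediate
17 | (2R,3S,4R)-7,8-bis(benzyloxy)-2-[4-(benzyloxy)phenyl]-6-[(E)-3-oxoprop-1-en-1-yl]chroman-3,4-diyl carbonate (cis-fused cyclic carbonate) | O=C/C=C/c1cc2c(c(OCc9ccccc9)c1OCc9ccccc9)O[C@H](c3ccc(OCc9ccccc9)cc3)[C@H](O4)[C@@H]2OC4=O | intermediate
18 | 2,3-dihydroxybenzaldehyde | O=Cc1cccc(O)c1O | starting material
19 | 2,3-bis(benzyloxy)benzaldehyde | O=Cc1cccc(OCc9ccccc9)c1OCc9ccccc9 | intermediate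
20 | 2,3-bis(benzyloxy)phenyl formate (not isolated) | O=COc1cccc(OCc9ccccc9)c1OCc9ccccc9 | intermediate
21 | 2,3-bis(benzyloxy)phenol | Oc1cccc(OCc9ccccc9)c1OCc9ccccc9 | intermediate
22 | (2R,3S,4R)-7,8-bis(benzyloxy)-6-[(4R)-7,8-bis(benzyloxy)-2-hydroxychroman-4-yl]-2-[4-(benzyloxy)phenyl]chroman-3,4-diyl carbonate, both lactol epimers (not isolated) | OC1C[C@@H](c3cc4c(c(OCc9ccccc9)c3OCc9ccccc9)O[C@H](c5ccc(OCc9ccccc9)cc5)[C@H](O6)[C@@H]4OC6=O)c2ccc(OCc9ccccc9)c(OCc9ccccc9)c2O1 | intermediate
23 | (2R,3S,4R)-6-[(4R)-2-acetoxy-7,8-bis(benzyloxy)chroman-4-yl]-7,8-bis(benzyloxy)-2-[4-(benzyloxy)phenyl]chroman-3,4-diyl carbonate, both anomers | CC(=O)OC1C[C@@H](c3cc4c(c(OCc9ccccc9)c3OCc9ccccc9)O[C@H](c5ccc(OCc9ccccc9)cc5)[C@H](O6)[C@@H]4OC6=O)c2ccc(OCc9ccccc9)c(OCc9ccccc9)c2O1 | intermediate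
24 | potassium [4-(benzyloxy)phenyl]trifluoroborate | [K+].F[B-](F)(F)c1ccc(OCc9ccccc9)cc1 | starting material
25 | (2R,3S,4R)-7,8-bis(benzyloxy)-6-[(2S,4R)-7,8-bis(benzyloxy)-2-[4-(benzyloxy)phenyl]chroman-4-yl]-2-[4-(benzyloxy)phenyl]chroman-3,4-diyl carbonate (upper unit 2,4-trans) | c9ccccc9COc1ccc([C@@H]2C[C@@H](c4cc5c(c(OCc9ccccc9)c4OCc9ccccc9)O[C@H](c6ccc(OCc9ccccc9)cc6)[C@H](O7)[C@@H]5OC7=O)c3ccc(OCc9ccccc9)c(OCc9ccccc9)c3O2)cc1 | intermediate
26 | (2R,3R,4R)-7,8-bis(benzyloxy)-6-[(2S,4R)-7,8-bis(benzyloxy)-2-[4-(benzyloxy)phenyl]chroman-4-yl]-2-[4-(benzyloxy)phenyl]chroman-3,4-diol | c9ccccc9COc1ccc([C@@H]2C[C@@H](c4cc5c(c(OCc9ccccc9)c4OCc9ccccc9)O[C@H](c6ccc(OCc9ccccc9)cc6)[C@H](O)[C@@H]5O)c3ccc(OCc9ccccc9)c(OCc9ccccc9)c3O2)cc1 | intermediate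
27 | (2R,3R,4R)-6-[(2S,4S)-7,8-dihydroxy-2-(4-hydroxyphenyl)chroman-4-yl]-2-(4-hydroxyphenyl)chroman-3,4,7,8-tetrol | Oc1ccc([C@@H]2C[C@@H](c3cc4c(c(O)c3O)O[C@H](c3ccc(O)cc3)[C@H](O)[C@@H]4O)c3ccc(O)c(O)c3O2)cc1 | target

## Step count and least certain steps

Total: 15 steps (13 in the main line and 2 for phenol 21). Longest linear sequence: 13 steps (steps 1–9 and 12–15).

**Step 7 (key step).**
- **Risk:** When silver ionises the C3–I bond, participation by the ring oxygen O1 or migration of ring D could compete with the acetate, giving ring contraction or rearrangement. O1 is antiperiplanar to the equatorial C3–I bond in the conformer with an equatorial C2 aryl, whereas the acetate needs the less favoured diaxial conformer. Over-iodination of the electron-rich rings and solvolysis at C4 in hot acetic acid are secondary risks.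
- **Fallback (from 10, back at 13):** Dimethyldioxirane in acetone at −20 °C should epoxidise 10 on the face away from the aryl group to give the 2,3-trans epoxide F1. Acetic acid added cold opens it at benzylic C4 with inversion to the 2,3-trans-3,4-trans hydroxy acetate F2. Dess–Martin oxidation gives the 4-acetoxychroman-3-one F3. LiBH(s-Bu)3 at −78 °C should deliver hydride to the face opposite both the C2 aryl and the C4 acetate, giving the all-cis 4-acetate F4. K2CO3 in MeOH then gives 13.

**Step 12.**
- **Risk:** The iminium ion of 17 is deactivated because ring D donates into the β-carbon through O1 (para) and O7 (ortho), so conversion may be low. Attack of 21 through the position para to its hydroxyl would give an open-chain adduct that cannot close to the lactol.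
- **Fallback (from 13 and 9, back at 27):** CDI converts 13 to the bromo carbonate F7. Pd(OAc)2, PPh3 and HCO2Na in DMF remove the bromine to give the C6–H carbonate F8. BF3·OEt2 at −78 °C ionises alcohol 9, whose own C6 is blocked by bromine, and C6 of F8 should attack the C4 cation anti to the C2 aryl to give the 2,4-trans coupled bromide F9. K2CO3 in MeOH gives the bromo diol F10. H2 over Pd/C with NaOAc removes the six benzyl groups and the aryl bromide to give 27. This is shorter but gives up catalyst control of upper C4.

**Step 13.**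
- **Risk:** Loss of the kinetic 2,4-trans selectivity, either by poor facial discrimination or by Lewis acid-promoted reopening of the new benzylic O1–C2 bond, which would drift toward the more stable 2,4-cis isomer. Slow aryl transfer from boron is a secondary risk.
- **Fallback (from 22, back at 25):** Lactol 22 is isolated instead of being acetylated. Aryl transfer from 7 with Et2Zn and a chiral amino alcohol ligand (the enantiomer selective for the R carbinol), which tolerates the carbonate, gives the (1R,3R) phenol carbinol F11. Mitsunobu cyclisation (PPh3, DIAD) closes O1–C2 with inversion to 25.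

**Step 4.**
- **Risk:** Low conversion or enantioselectivity on a chromone carrying an 8-benzyloxy group next to O1, protodeboronation of the electron-rich boronic acid, and coupling at the C–Br bond if zerovalent palladium accumulates.
- **Fallback (from 3, back at 9):** Claisen–Schmidt condensation of 3 with commercial 4-(benzyloxy)benzaldehyde (KOH, EtOH) gives the chalcone F5. NaOAc in refluxing EtOH cyclises it to the racemic chromanone F6. Asymmetric transfer hydrogenation with RuCl(p-cymene)[(S,S)-TsDPEN] or its antipode (HCO2H/Et3N), chosen so that the 2S ketone reacts fast, resolves F6 kinetically and gives 9 directly. The unreacted 2R ketone can be racemised with base and recycled.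

## Further compounds

F1 | step 7 | (2R)-7,8-bis(benzyloxy)-2-[4-(benzyloxy)phenyl]-6-bromo-3,4-epoxychroman, epoxide oxygen trans to the C2 aryl | Brc1cc2c(c(OCc9ccccc9)c1OCc9ccccc9)O[C@H](c3ccc(OCc9ccccc9)cc3)[C@@H](O4)[C@H]24
F2 | step 7 | (2R,3R,4R)-7,8-bis(benzyloxy)-2-[4-(benzyloxy)phenyl]-6-bromo-3-hydroxychroman-4-yl acetate, 2,3-trans-3,4-trans | Brc1cc2c(c(OCc9ccccc9)c1OCc9ccccc9)O[C@H](c3ccc(OCc9ccccc9)cc3)[C@@H](O)[C@@H]2OC(C)=O
F3 | step 7 | (2R,4R)-7,8-bis(benzyloxy)-2-[4-(benzyloxy)phenyl]-6-bromo-3-oxochroman-4-yl acetate, 2,4-cis | Brc1cc2c(c(OCc9ccccc9)c1OCc9ccccc9)O[C@H](c3ccc(OCc9ccccc9)cc3)C(=O)[C@@H]2OC(C)=O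
F4 | step 7 | (2R,3S,4R)-7,8-bis(benzyloxy)-2-[4-(benzyloxy)phenyl]-6-bromo-3-hydroxychroman-4-yl acetate, all-cis | Brc1cc2c(c(OCc9ccccc9)c1OCc9ccccc9)O[C@H](c3ccc(OCc9ccccc9)cc3)[C@H](O)[C@@H]2OC(C)=O
F5 | step 4 | (E)-1-[3,4-bis(benzyloxy)-5-bromo-2-hydroxyphenyl]-3-[4-(benzyloxy)phenyl]prop-2-en-1-one | O=C(/C=C/c1ccc(OCc9ccccc9)cc1)c1cc(Br)c(OCc9ccccc9)c(OCc9ccccc9)c1O
F6 | step 4 | racemic 7,8-bis(benzyloxy)-2-[4-(benzyloxy)phenyl]-6-bromochroman-4-one | Brc1cc2c(c(OCc9ccccc9)c1OCc9ccccc9)OC(c3ccc(OCc9ccccc9)cc3)CC2=O
F7 | step 12 | (2R,3S,4R)-7,8-bis(benzyloxy)-2-[4-(benzyloxy)phenyl]-6-bromochroman-3,4-diyl carbonate | Brc1cc2c(c(OCc9ccccc9)c1OCc9ccccc9)O[C@H](c3ccc(OCc9ccccc9)cc3)[C@H](O4)[C@@H]2OC4=O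
F8 | step 12 | (2R,3S,4R)-7,8-bis(benzyloxy)-2-[4-(benzyloxy)phenyl]chroman-3,4-diyl carbonate | c1cc2c(c(OCc9ccccc9)c1OCc9ccccc9)O[C@H](c3ccc(OCc9ccccc9)cc3)[C@H](O4)[C@@H]2OC4=O
F9 | step 12 | (2R,3S,4R)-7,8-bis(benzyloxy)-6-[(2S,4S)-7,8-bis(benzyloxy)-2-[4-(benzyloxy)phenyl]-6-bromochroman-4-yl]-2-[4-(benzyloxy)phenyl]chroman-3,4-diyl carbonate, upper unit 2,4-trans | c9ccccc9COc1ccc([C@@H]2C[C@@H](c4cc5c(c(OCc9ccccc9)c4OCc9ccccc9)O[C@H](c6ccc(OCc9ccccc9)cc6)[C@H](O7)[C@@H]5OC7=O)c3cc(Br)c(OCc9ccccc9)c(OCc9ccccc9)c3O2)cc1
F10 | step 12 | (2R,3R,4R)-7,8-bis(benzyloxy)-6-[(2S,4S)-7,8-bis(benzyloxy)-2-[4-(benzyloxy)phenyl]-6-bromochroman-4-yl]-2-[4-(benzyloxy)phenyl]chroman-3,4-diol | c9ccccc9COc1ccc([C@@H]2C[C@@H](c4cc5c(c(OCc9ccccc9)c4OCc9ccccc9)O[C@H](c6ccc(OCc9ccccc9)cc6)[C@H](O)[C@@H]5O)c3cc(Br)c(OCc9ccccc9)c(OCc9ccccc9)c3O2)cc1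
F11 | step 13 | (2R,3S,4R)-7,8-bis(benzyloxy)-6-[(1R,3R)-1-[3,4-bis(benzyloxy)-2-hydroxyphenyl]-3-[4-(benzyloxy)phenyl]-3-hydroxypropyl]-2-[4-(benzyloxy)phenyl]chroman-3,4-diyl carbonate (locant 1 = diarylmethine carbon, locant 3 = carbinol carbon) | c9ccccc9COc1ccc([C@H](O)C[C@@H](c4cc5c(c(OCc9ccccc9)c4OCc9ccccc9)O[C@H](c6ccc(OCc9ccccc9)cc6)[C@H](O7)[C@@H]5OC7=O)c3ccc(OCc9ccccc9)c(OCc9ccccc9)c3O)cc1
A1 | alternative 1 | 2-ethoxy-7,8-bis(benzyloxy)-4-(lower unit-6-yl)chroman, 2,4-cis acetal, lower diol as acetonide | CCO[C@H]1C[C@@H](c3cc4c(c(OCc9ccccc9)c3OCc9ccccc9)O[C@H](c5ccc(OCc9ccccc9)cc5)[C@H](O6)[C@@H]4OC6(C)C)c2ccc(OCc9ccccc9)c(OCc9ccccc9)c2O1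
A2 | alternative 1 | [3,4-bis(benzyloxy)-2-hydroxyphenyl](lower unit-6-yl)methanol, lower diol as acetonide, carbinol centre undefined | OC(c1ccc(OCc9ccccc9)c(OCc9ccccc9)c1O)c3cc4c(c(OCc9ccccc9)c3OCc9ccccc9)O[C@H](c5ccc(OCc9ccccc9)cc5)[C@H](O6)[C@@H]4OC6(C)C
A3 | alternative 2 | all-cis 4,7,8-tris(benzyloxy)-2-[4-(benzyloxy)phenyl]chroman-3-yl pivalate | c1cc2c(c(OCc9ccccc9)c1OCc9ccccc9)O[C@H](c1ccc(OCc9ccccc9)cc1)[C@H](OC(=O)C(C)(C)C)[C@@H]2OCc9ccccc9
A4 | alternative 2 | 3,4-bis(benzyloxy)-2-hydroxybenzaldehyde dibenzyl acetal | Oc1c(C(OCc9ccccc9)OCc9ccccc9)ccc(OCc9ccccc9)c1OCc9ccccc9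
A5 | alternative 2 | (Z)-2-[4-(benzyloxy)phenyl]ethenyl pivalate | CC(C)(C)C(=O)O/C=C\c1ccc(OCc9ccccc9)cc1
A6 | alternative 3 | all-cis 7,8-bis(benzyloxy)-2-[4-(benzyloxy)phenyl]chroman-3,4-diol acetonide | c1cc2c(c(OCc9ccccc9)c1OCc9ccccc9)O[C@H](c1ccc(OCc9ccccc9)cc1)[C@H](O6)[C@@H]2OC6(C)C
A7 | alternative 3 | cis-[5-[3,4-bis(benzyloxy)-2-hydroxyphenyl]-2,2-dimethyl-1,3-dioxolan-4-yl][4-(benzyloxy)phenyl]methanone, configured as C3 and C4 of A6 | c1cc(c(O)c(OCc9ccccc9)c1OCc9ccccc9)[C@H]2OC(C)(C)O[C@H]2C(=O)c1ccc(OCc9ccccc9)cc1
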